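**Retrosynthetic overview**

- The target is opened at the two phenol O–benzyl bonds and at the carbinol, which comes from an aryl ketone by oxazaborolidine reduction; the ketone comes from a syringyl Grignard reagent and a trans-4-(arylmethyl)oxolane-3-carbaldehyde.
- The formyl oxolane is disconnected by a Lewis-acid Prins–pinacol rearrangement of a (4S)-4-alkenyl-1,3-dioxolane, which forms the ring bonds C4–C5 and C2–C3 and both ring stereocentres; this is the only ring formed in the route.
- The alkenyl dioxolane comes from cross-metathesis of O-benzyl eugenol with (S)-4-vinyl-1,3-dioxolane, itself made from (S)-but-3-ene-1,2-diol and dimethoxymethane.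
- Feature on which the strategy rests: an oxolane whose O1 is flanked by two CH2 groups (C2 and C5), with an oxidised exocyclic carbon (the carbinol) on C3 and the guaiacylmethyl group on C4, which is the 3-acyl-4-alkyloxolane pattern that an alkenyl-dioxolane rearrangement delivers.

Key step: step 4

Remark on the chemistry: 4-bromo-2,6-dimethoxyphenol is taken as a purchasable compound (it is the para-bromination product of 2,6-dimethoxyphenol).

**Route**

Step 1
Reactants: 1 eugenol; 2 benzyl bromide
Product: 3 4-allyl-1-(benzyloxy)-2-methoxybenzene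
Conditions: K2CO3, acetone, reflux
Reagents that add atoms: none
Why: Williamson ether synthesis on the phenoxide, under carbonate conditions mild enough that the allyl double bond should not migrate into conjugation.

Step 2
Reactants: 4 (S)-but-3-ene-1,2-diol; 5 dimethoxymethane
Product: 6 (4S)-4-ethenyl-1,3-dioxolane
Conditions: CH2(OMe)2 (excess), TsOH·H2O (cat.), LiBr (cat.), rt; distillation
Reagents that add atoms: none
Why: Acid-catalysed transacetalisation closes the five-membered formal without breaking any bond to the stereocentre, so the S configuration is carried over unchanged.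

Step 3
Reactants: 3 4-allyl-1-(benzyloxy)-2-methoxybenzene; 6 (4S)-4-ethenyl-1,3-dioxolane
Product: 7 (4S)-4-{(1E)-3-[4-(benzyloxy)-3-methoxyphenyl]prop-1-en-1-yl}-1,3-dioxolane
Conditions: second-generation Grubbs catalyst RuCl2(=CHPh)(PCy3)(H2IMes) (5 mol %), 1,4-benzoquinone (10 mol %), CH2Cl2, 40 °C, 3 in excess (2 equiv)
Reagents that add atoms: none
Why: Olefin cross-metathesis pairs the quickly homodimerising allylarene (whose dimer re-enters the cycle) with the slowly homodimerising allylic-ether olefin so that the cross product should dominate with the thermodynamically preferred E geometry, benzoquinone suppresses Ru–H migration of the allyl double bond, and the stereocentre is not involved.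

Step 4
Reactants: 7 (4S)-4-{(1E)-3-[4-(benzyloxy)-3-methoxyphenyl]prop-1-en-1-yl}-1,3-dioxolane
Product: 9 (3R,4R)-4-[4-(benzyloxy)-3-methoxybenzyl]oxolane-3-carbaldehyde, via tin-bound oxocarbenium ion 8 (not isolated)
Conditions: SnCl4 (2.5 equiv), CH2Cl2 (0.02 M), −78 → −20 °C; aq. NaHCO3; then DBU (0.2 equiv), CH2Cl2, rt
Reagents that add atoms: none
Why: SnCl4 opens the formal at the allylic oxygen to give oxocarbenium ion 8 on the primary oxygen, whose CH2 carbon bonds to the distal alkene carbon (C5–C4 of 9) through a six-membered chair while the diol CH2 carbon ends on the proximal alkene carbon (C2–C3) and the former carbinol carbon leaves the ring as the formyl group; the closest known reaction type is the Lewis-acid Prins–pinacol rearrangement of 4-alkenyl-1,3-dioxolanes to 3-acyloxolanes. The oxolane is closed either by 6-endo Prins cyclisation to an oxan-4-yl cation and ring-contracting 1,2-shift of the ring CH2 (pinacol step) or, more likely for an alkene with no cation-stabilising group on its proximal carbon, by charge-accelerated 2-oxonia-Cope rearrangement and aldol closure of the resulting tin enolate on the new oxocarbenium ion (five-membered ring, enol exocyclic, endo with respect to the C=O+ bond, as in the aza-Cope–Mannich reaction). The benzyl-bearing centre C4 of 9 is set by transfer of chirality from the 4S C–O centre of 7, which is destroyed: in the chair with the bulky Cl4Sn–O bond equatorial and the E-alkene holding its CH2Ar group equatorial, C–C bond formation should give the R configuration. The formyl-bearing centre C3 follows as R (trans) either directly from the suprafacial shift in that chair or, because it is α to the aldehyde, by DBU equilibration to the more stable trans isomer. The step needs the alkene and not the electron-rich arene to capture the oxocarbenium ion, which the six-membered transition state secures against a nine-membered one, and it needs a single chair, which rests on the equatorial preference of the stannylated oxygen and on the E-purity of 7, since the other chair or the Z-alkene would lead to the enantiomer.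

Step 5
Reactants: 10 4-bromo-2,6-dimethoxyphenol; 2 benzyl bromide
Product: 11 2-(benzyloxy)-5-bromo-1,3-dimethoxybenzene
Conditions: K2CO3, DMF, 60 °C
Reagents that add atoms: none
Why: Williamson ether synthesis on the hindered but acidic phenol, for which a polar aprotic solvent and gentle heating should suffice.

Step 6
Reactants: 11 2-(benzyloxy)-5-bromo-1,3-dimethoxybenzene; 9 (3R,4R)-4-[4-(benzyloxy)-3-methoxybenzyl]oxolane-3-carbaldehyde
Product: 13 [(3R,4R)-4-[4-(benzyloxy)-3-methoxybenzyl]oxolan-3-yl][4-(benzyloxy)-3,5-dimethoxyphenyl]methanol as a mixture of carbinol epimers, via arylmagnesium bromide 12 (not isolated)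
Conditions: Mg, THF, reflux (I2 to start); then 9, THF, −78 → 0 °C; aq. NH4Cl
Reagents that add atoms: none
Why: Grignard formation by magnesium insertion and 1,2-addition to the aldehyde at low temperature (to limit enolisation of the α-branched aldehyde) builds the aryl–carbinol bond, and the carbinol configuration is left uncontrolled because steps 7 and 8 reset it.

Step 7
Reactants: 13 [(3R,4R)-4-[4-(benzyloxy)-3-methoxybenzyl]oxolan-3-yl][4-(benzyloxy)-3,5-dimethoxyphenyl]methanol as a mixture of carbinol epimers
Product: 14 [(3R,4R)-4-[4-(benzyloxy)-3-methoxybenzyl]oxolan-3-yl][4-(benzyloxy)-3,5-dimethoxyphenyl]methanone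
Conditions: Dess–Martin periodinane, CH2Cl2, rt
Reagents that add atoms: none
Why: Dess–Martin oxidation of the secondary benzylic alcohol converges both epimers on one ketone, whose α-centre sits in the more stable trans arrangement (any cis isomer could be equilibrated with DBU).

Step 8
Reactants: 14 [(3R,4R)-4-[4-(benzyloxy)-3-methoxybenzyl]oxolan-3-yl][4-(benzyloxy)-3,5-dimethoxyphenyl]methanone
Product: 15 (S)-[(3R,4R)-4-[4-(benzyloxy)-3-methoxybenzyl]oxolan-3-yl][4-(benzyloxy)-3,5-dimethoxyphenyl]methanol
Conditions: (R)-2-methyl-CBS-oxazaborolidine (0.2 equiv), BH3·SMe2 (1.0 equiv), THF, −20 °C; then MeOH/H2O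
Reagents that add atoms: none
Why: Corey–Bakshi–Shibata reduction with the aryl group as the large substituent should deliver hydride from the (R)-catalyst to the face that gives the S carbinol, and the Felkin–Anh preference of the adjacent ring stereocentre (hydride anti to C4, the more substituted ring neighbour) is expected to point the same way.

Step 9
Reactants: 15 (S)-[(3R,4R)-4-[4-(benzyloxy)-3-methoxybenzyl]oxolan-3-yl][4-(benzyloxy)-3,5-dimethoxyphenyl]methanol
Product: 16 4-[(S)-hydroxy{(3R,4R)-4-[(4-hydroxy-3-methoxyphenyl)methyl]oxolan-3-yl}methyl]-2,6-dimethoxyphenol (CNP0307127.1)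
Conditions: H2 (1 atm), 10% Pd/C, EtOAc, rt, stopped at complete debenzylation
Reagents that add atoms: none
Why: Catalytic hydrogenolysis cleaves the two aryl benzyl ethers far faster than the secondary benzylic C–OH bond in a neutral aprotic solvent, and no stereocentre is touched.

**Compound list**

1 | eugenol | COc1cc(CC=C)ccc1O | starting material
2 | benzyl bromide | BrCc1ccccc1 | starting material
3 | 4-allyl-1-(benzyloxy)-2-methoxybenzene | COc1cc(CC=C)ccc1OCc1ccccc1 | intermediate
4 | (S)-but-3-ene-1,2-diol | C=C[C@H](O)CO | starting material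
5 | dimethoxymethane | COCOC | starting material
6 | (4S)-4-ethenyl-1,3-dioxolane | C=C[C@H]1COCO1 | intermediate
7 | (4S)-4-{(1E)-3-[4-(benzyloxy)-3-methoxyphenyl]prop-1-en-1-yl}-1,3-dioxolane | COc1cc(C/C=C/[C@H]2COCO2)ccc1OCc1ccccc1 | intermediate
8 | (2S,3E)-5-[4-(benzyloxy)-3-methoxyphenyl]-1-(methylideneoxonio)pent-3-en-2-yl tetrachlorostannate, the ring-opened oxocarbenium zwitterion | C=[O+]C[C@@H](O[Sn-](Cl)(Cl)(Cl)Cl)/C=C/Cc1ccc(OCc2ccccc2)c(OC)c1 | intermediate
9 | (3R,4R)-4-[4-(benzyloxy)-3-methoxybenzyl]oxolane-3-carbaldehyde | COc1cc(C[C@H]2COC[C@@H]2C=O)ccc1OCc1ccccc1 | intermediate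
10 | 4-bromo-2,6-dimethoxyphenol | COc1cc(Br)cc(OC)c1O | starting material
11 | 2-(benzyloxy)-5-bromo-1,3-dimethoxybenzene | COc1cc(Br)cc(OC)c1OCc1ccccc1 | intermediate
12 | [4-(benzyloxy)-3,5-dimethoxyphenyl]magnesium bromide | COc1cc([Mg]Br)cc(OC)c1OCc1ccccc1 | intermediate
13 | [(3R,4R)-4-[4-(benzyloxy)-3-methoxybenzyl]oxolan-3-yl][4-(benzyloxy)-3,5-dimethoxyphenyl]methanol, mixture of carbinol epimers | COc1cc(C[C@H]2COC[C@@H]2C(O)c2cc(OC)c(OCc3ccccc3)c(OC)c2)ccc1OCc1ccccc1 | intermediate
14 | [(3R,4R)-4-[4-(benzyloxy)-3-methoxybenzyl]oxolan-3-yl][4-(benzyloxy)-3,5-dimethoxyphenyl]methanone | COc1cc(C[C@H]2COC[C@@H]2C(=O)c2cc(OC)c(OCc3ccccc3)c(OC)c2)ccc1OCc1ccccc1 | intermediate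
15 | (S)-[(3R,4R)-4-[4-(benzyloxy)-3-methoxybenzyl]oxolan-3-yl][4-(benzyloxy)-3,5-dimethoxyphenyl]methanol | COc1cc(C[C@H]2COC[C@@H]2[C@H](O)c2cc(OC)c(OCc3ccccc3)c(OC)c2)ccc1OCc1ccccc1 | intermediate
16 | 4-[(S)-hydroxy{(3R,4R)-4-[(4-hydroxy-3-methoxyphenyl)methyl]oxolan-3-yl}methyl]-2,6-dimethoxyphenol | COc1cc(C[C@H]2COC[C@@H]2[C@H](O)c2cc(OC)c(O)c(OC)c2)ccc1O | target

**Step count**

Total steps: 9. Longest linear sequence: 7 steps (steps 1, 3, 4, 6, 7, 8, 9).

**Steps most likely to fail**

Step 4. The methylene acetal may ionise sluggishly, and the electron-rich arene may be alkylated intermolecularly. A stepwise cation may suffer a 1,2-hydride shift to an oxan-3-one instead of ring contraction. Chirality may leak through the chair with the axial C–O bond or through a reversible oxonia-Cope equilibrium, eroding enantiopurity. The fallback uses known chemistry and sets out from 3. Cross-metathesis of 3 with allyl methyl carbonate (second-generation Grubbs catalyst RuCl2(=CHPh)(PCy3)(H2IMes), CH2Cl2, 40 °C) would give (2E)-4-[4-(benzyloxy)-3-methoxyphenyl]but-2-en-1-yl methyl carbonate F1. Iridium-catalysed asymmetric allylic alkylation with dimethyl malonate ([Ir(cod)Cl]2, enantiopure O,O′-(1,1′-binaphthalene-2,2′-diyl) N,N-bis(1-phenylethyl)phosphoramidite of the sense that delivers the 2S product, 1,5,7-triazabicyclo[4.4.0]dec-5-ene cat., THF, rt) would give the branched dimethyl 2-[(2S)-1-[4-(benzyloxy)-3-methoxyphenyl]but-3-en-2-yl]propanedioate F2, which sets the benzyl-bearing centre. LiAlH4 (THF, 0 °C) would reduce it to 2-[(2S)-1-[4-(benzyloxy)-3-methoxyphenyl]but-3-en-2-yl]propane-1,3-diol F3. Cleavage of the vinyl group (OsO4 cat., NaIO4, 2,6-lutidine, dioxane/H2O; then NaBH4) would give (2R)-2-[4-(benzyloxy)-3-methoxybenzyl]-3-(hydroxymethyl)butane-1,4-diol F4, whose second carbinol-bearing carbon is not stereogenic. Cyclodehydration (PPh3, DIAD, THF) would close the oxolane to {(4R)-4-[4-(benzyloxy)-3-methoxybenzyl]oxolan-3-yl}methanol F5 as a mixture of C3 epimers. Dess–Martin oxidation would give 9 together with its cis epimer (3S,4R)-4-[4-(benzyloxy)-3-methoxybenzyl]oxolane-3-carbaldehyde F6, and DBU equilibration would converge the mixture on 9, where the route is rejoined.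

Step 8. Facial selectivity may be poor if the α-branched ring carbon competes with the aryl group as the large substituent at the catalyst, or if catalyst control and substrate bias turn out to oppose each other. The fallback sets out from 14 and corrects the stereocentre by inversion instead of by reagent control. Reduction of 14 under substrate control (LiBH(s-Bu)3, THF, −78 °C) and chromatographic separation would give 15 together with its epimer (R)-[(3R,4R)-4-[4-(benzyloxy)-3-methoxybenzyl]oxolan-3-yl][4-(benzyloxy)-3,5-dimethoxyphenyl]methanol F7. Mitsunobu esterification of F7 (4-nitrobenzoic acid, PPh3, DIAD, toluene, −20 °C) would invert it to (S)-[(3R,4R)-4-[4-(benzyloxy)-3-methoxybenzyl]oxolan-3-yl][4-(benzyloxy)-3,5-dimethoxyphenyl]methyl 4-nitrobenzoate F8. Hydrolysis of F8 (LiOH, THF/H2O) would return 15.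

Step 9. Once the para-phenol is free, hydrogenolysis may go on to cleave the benzylic C–OH bond (over-reduction to the deoxy compound). The fallback sets out from 14 and moves debenzylation ahead of carbinol formation. Hydrogenolysis of 14 (H2, 10% Pd/C, EtOAc), where no benzylic C–OH bond is present, would give (4-hydroxy-3,5-dimethoxyphenyl)[(3R,4R)-4-(4-hydroxy-3-methoxybenzyl)oxolan-3-yl]methanone F9. Silylation (TBSCl, imidazole, DMF) would give the bis(tert-butyldimethylsilyl) ether [4-(tert-butyldimethylsilyloxy)-3,5-dimethoxyphenyl][(3R,4R)-4-[4-(tert-butyldimethylsilyloxy)-3-methoxybenzyl]oxolan-3-yl]methanone F10. Reduction as in step 8 would give (S)-[4-(tert-butyldimethylsilyloxy)-3,5-dimethoxyphenyl][(3R,4R)-4-[4-(tert-butyldimethylsilyloxy)-3-methoxybenzyl]oxolan-3-yl]methanol F11. Fluoride desilylation of F11 (Bu4NF, AcOH, THF, 0 °C) would give 16.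

**Further compounds**

F1 | step 4 | (2E)-4-[4-(benzyloxy)-3-methoxyphenyl]but-2-en-1-yl methyl carbonate | COC(=O)OC/C=C/Cc1ccc(OCc2ccccc2)c(OC)c1
F2 | step 4 | dimethyl 2-[(2S)-1-[4-(benzyloxy)-3-methoxyphenyl]but-3-en-2-yl]propanedioate | COc1cc(C[C@H](C(C(=O)OC)C(=O)OC)C=C)ccc1OCc1ccccc1
F3 | step 4 | 2-[(2S)-1-[4-(benzyloxy)-3-methoxyphenyl]but-3-en-2-yl]propane-1,3-diol | COc1cc(C[C@H](C(CO)CO)C=C)ccc1OCc1ccccc1
F4 | step 4 | (2R)-2-[4-(benzyloxy)-3-methoxybenzyl]-3-(hydroxymethyl)butane-1,4-diol | COc1cc(C[C@H](C(CO)CO)CO)ccc1OCc1ccccc1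
F5 | step 4 | {(4R)-4-[4-(benzyloxy)-3-methoxybenzyl]oxolan-3-yl}methanol, mixture of C3 epimers | COc1cc(C[C@H]2COCC2CO)ccc1OCc1ccccc1
F6 | step 4 | (3S,4R)-4-[4-(benzyloxy)-3-methoxybenzyl]oxolane-3-carbaldehyde | COc1cc(C[C@H]2COC[C@H]2C=O)ccc1OCc1ccccc1
F7 | step 8 | (R)-[(3R,4R)-4-[4-(benzyloxy)-3-methoxybenzyl]oxolan-3-yl][4-(benzyloxy)-3,5-dimethoxyphenyl]methanol | COc1cc(C[C@H]2COC[C@@H]2[C@@H](O)c2cc(OC)c(OCc3ccccc3)c(OC)c2)ccc1OCc1ccccc1
F8 | step 8 | (S)-[(3R,4R)-4-[4-(benzyloxy)-3-methoxybenzyl]oxolan-3-yl][4-(benzyloxy)-3,5-dimethoxyphenyl]methyl 4-nitrobenzoate | COc1cc(C[C@H]2COC[C@@H]2[C@H](OC(=O)c3ccc(cc3)[N+](=O)[O-])c3cc(OC)c(OCc4ccccc4)c(OC)c3)ccc1OCc1ccccc1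
F9 | step 9 | (4-hydroxy-3,5-dimethoxyphenyl)[(3R,4R)-4-(4-hydroxy-3-methoxybenzyl)oxolan-3-yl]methanone | COc1cc(C[C@H]2COC[C@@H]2C(=O)c2cc(OC)c(O)c(OC)c2)ccc1O
F10 | step 9 | [4-(tert-butyldimethylsilyloxy)-3,5-dimethoxyphenyl][(3R,4R)-4-[4-(tert-butyldimethylsilyloxy)-3-methoxybenzyl]oxolan-3-yl]methanone | COc1cc(C[C@H]2COC[C@@H]2C(=O)c2cc(OC)c(O[Si](C)(C)C(C)(C)C)c(OC)c2)ccc1O[Si](C)(C)C(C)(C)C
F11 | step 9 | (S)-[4-(tert-butyldimethylsilyloxy)-3,5-dimethoxyphenyl][(3R,4R)-4-[4-(tert-butyldimethylsilyloxy)-3-methoxybenzyl]oxolan-3-yl]methanol | COc1cc(C[C@H]2COC[C@@H]2[C@H](O)c2cc(OC)c(O[Si](C)(C)C(C)(C)C)c(OC)c2)ccc1O[Si](C)(C)C(C)(C)C
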